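Slowness is what the red run shows first: at 0.12 M and 20 °C the reading after 3.00 min is 0.9% of product, inside a scatter of 1 percentage point, and then product climbs to 31.6% by 12.0 min. From that run and the blue one I have to judge elm, alder, larch and ash.

| flask | starting material | temperature | remark | time |
|---|---|---|---|---|
| red | 0.12 M | 20 °C | run made earlier |  |
| blue | 0.62 M | 35 °C | run made earlier |  |
| elm | 0.15 M | 45 °C |  | 25 min |
| alder | 0.25 M | 25 °C |  | 25 min |
| larch | 0.25 M | 40 °C |  | 25 min |
| ash | 0.80 M | 40 °C |  | 25 min |

| red: time / min | red: product / % | blue: time / min | blue: product / % |
|---|---|---|---|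
| 1.00 | 1.3 | 1.50 | 14.2 |
| 3.00 | 0.9 | 3.00 | 29.5 |
| 6.00 | 9.7 | 5.00 | 40.7 |
| 8.00 | 17.5 | 6.00 | 41.5 |
| 12.0 | 31.6 | 8.00 | 44.1 |

(scatter of a reading: 1 percentage point)

1. all flasks from highest to lowest amount of product, in percent of the starting material charged, at 25 min (elm / alder / larch / ash)
2. the same order at 2.5 min (elm / alder / larch / ash)
3. the amount of product, in percent of the starting material charged of the flask you put first, at 25 min
4. the amount of product, in percent of the starting material charged of the flask you put last, at 25 min

- a reading or a percentage of product counts all its forms, free or not

I take the blue run in slow motion. In the first instants, at 0.62 M and 35 °C, the wait seen in red is not visible: 14.2% stands after 1.50 min. Blue differs from red in both charge and temperature, so either may shorten the wait; I expect alder, the coldest flask, to trail at 2.5 min. In the middle, product reaches 40.7% by 5.00 min. Then it nearly stops: the next 3.00 min add 3.4 points, and the last reading is 44.1%.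

I read that stop as starting material leaving by a second route, one that speeds up with concentration. Product readings can't prove this. If it holds, product and loss compete throughout, and their ratio, a selectivity factor, falls as the charge c rises. I take the simplest form, a ratio of E/c, so the final yield is E/(E+c). Blue gives E = 0.489 M, the even charge: the charge at which product and loss are equal.

This is a reading from one run at one temperature, so I expect errors of some points. My reckoning puts elm at 76.5%, alder and larch at 66.2%, and ash at 37.9%. That reckoning can't separate larch from alder, which share a charge; I put larch above alder at 25 min as a judgement, larch being the hotter. At 2.5 min I put elm first, then larch, ash and alder: larch and ash share 40 °C, and ash has the lower ceiling.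

The forecast, which sees “a limit in product concentration”, gives elm > larch > alder > ash at 25 min and ash > elm > larch > alder at 2.5 min, with 98% first and 36% last, so it stands near me on ash and far from me on elm.

The flasks give elm > larch > alder > ash at 25 min, with elm at 79.0% and ash at 44.0%, and elm > larch > ash > alder at 2.5 min.

    starting material → intermediate A (k = 0.00340 s⁻¹, Ea = 86.0 kJ mol⁻¹)
    intermediate A → intermediate B (k = 0.0120 s⁻¹, Ea = 92.0 kJ mol⁻¹)
    intermediate B → intermediate C (k = 0.0140 s⁻¹, Ea = 77.0 kJ mol⁻¹)
    intermediate C → product (k = 0.0120 s⁻¹, Ea = 83.0 kJ mol⁻¹)
    starting material + product ⇌ idle adduct, settled at all times (K = 10.0 M⁻¹, ΔH = −60.0 kJ mol⁻¹)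
    2 starting material → homo dimer (k = 0.0110 M⁻¹ s⁻¹, Ea = 66.0 kJ mol⁻¹)
    (constants at 25 °C)

In ash the lost part is homo dimer, 56.0% of the charge at 25.0 min; with the dimerisation of starting material struck out, ash gives >99.9% instead of 44.0%, so that step is why product stops short. The even charge from blue, 0.489 M, had put elm at 76.5% and ash at 37.9%, against 79.0% and 44.0%. A flask like elm kept at 30 °C has the same charge, so E again gives 76.5%, and that flask ends at 73.0%.

The numbers in the tables are calculated for substances that don't exist; scatter was added.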